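The pyran ring F of the lower (epigallocatechin) unit is disconnected across C4–C4a and O1–C8a, so that its whole O1–C2–C3–C4 chain is clipped onto a preformed 4-aryl-epiafzelechin. The key step is a palladium/norbornene annulation: aryl iodide 7 (iodine on C8a of benzo ring D) and γ-iodo alcohol 15 give the chroman in one operation by ortho C–H alkylation at C4a and ipso C–O coupling at C8a. It exploits that C8a is flanked by C8, which already carries the upper flavan (the obligatory ortho blocker; it also locks the 4→8 connectivity), and by the only free ortho position, C4a–H. Both lower stereocentres come from an Evans glycolate aldol.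

Key step: step 9

Remark: (−)-epiafzelechin (2R,3R) is taken as a purchasable natural flavan-3-ol. Rings are lettered A (benzo), B (aryl), C (pyran) in the upper unit and D, E, F likewise in the lower unit; atom numbers are flavan numbers within each unit. The target is (−)-epiafzelechin-(4β→8)-(−)-epigallocatechin (upper 2R,3R,4R; lower 2R,3R).

Step 1
Reactants: 1 (−)-epiafzelechin
Product: 2 3,5,7,4'-tetra-O-benzyl-(−)-epiafzelechin
Conditions: NaH, BnBr, DMF, 0 °C to rt
Reagents that add atoms: benzyl bromide, BrCc1ccccc1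
Why: Williamson etherification of the three phenols and the C3 hydroxyl; no stereocentre is touched, and the 3-O-benzyl group removes the only free hydroxyl that could interfere with the later palladium step.

Step 2
Reactants: 2 3,5,7,4'-tetra-O-benzyl-(−)-epiafzelechin
Product: 3 3,5,7,4'-tetra-O-benzyl-4β-(2-ethoxyethoxy)-(−)-epiafzelechin
Conditions: DDQ, 2-ethoxyethanol, CH2Cl2, rt
Reagents that add atoms: 2-ethoxyethanol, CCOCCO
Why: DDQ benzylic oxidation: hydride abstraction at C4 gives the cation stabilised by the 5,7-dialkoxy ring A, which 2-ethoxyethanol should trap anti to the 3-benzyloxy group (4β); this centre is ionised again in step 4, so its configuration is not critical.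

Step 3
Reactants: 4 5-iodoresorcinol
Product: 5 1,3-bis(benzyloxy)-5-iodobenzene
Conditions: BnBr, K2CO3, DMF, 60 °C
Reagents that add atoms: benzyl bromide, BrCc1ccccc1
Why: double Williamson etherification of the resorcinol; the aryl iodide is inert to K2CO3.

Step 4
Reactants: 3 3,5,7,4'-tetra-O-benzyl-4β-(2-ethoxyethoxy)-(−)-epiafzelechin, 5 1,3-bis(benzyloxy)-5-iodobenzene
Product: 7 4β-[2,4-bis(benzyloxy)-6-iodophenyl]-3,5,7,4'-tetra-O-benzyl-(−)-epiafzelechin, via flavan-4-yl cation triflate 6 (not isolated)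
Conditions: TMSOTf (cat.), 5 (5 equiv), CH2Cl2, −78 to −30 °C, slow addition of 3
Reagents that add atoms: none
Why: Lewis-acid Friedel–Crafts C4-arylation of a 4-alkoxyflavan: TMSOTf ionises the C4 acetal to cation 6, which the iodoarene should attack para to one benzyloxy group and next to iodine (the site preferred by 1-halo-3,5-dialkoxybenzenes in Friedel–Crafts-type substitutions), from the β face anti to the α-oriented 2-aryl and 3-benzyloxy groups, so that C4 is set 4β (3,4-trans).

Step 5
Reactants: 8 (S)-4-benzyloxazolidin-2-one, 9 (benzyloxy)acetyl chloride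
Product: 10 (S)-4-benzyl-3-[(benzyloxy)acetyl]oxazolidin-2-one
Conditions: n-BuLi, THF, −78 °C
Reagents that add atoms: none
Why: N-acylation of the lithiated oxazolidinone with the acid chloride (standard loading of an Evans auxiliary); the auxiliary stereocentre is not touched.

Step 6
Reactants: 10 (S)-4-benzyl-3-[(benzyloxy)acetyl]oxazolidin-2-one, 11 3,4,5-tris(benzyloxy)benzaldehyde
Product: 13 (S)-4-benzyl-3-[(2S,3R)-2-(benzyloxy)-3-hydroxy-3-[3,4,5-tris(benzyloxy)phenyl]propanoyl]oxazolidin-2-one, via Z boron enolate 12 (not isolated)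
Conditions: Bu2BOTf, Et3N, CH2Cl2, −78 to 0 °C; 11, −78 to 0 °C; then MeOH, pH 7 buffer, H2O2
Reagents that add atoms: none
Why: Evans syn aldol of the Z dibutylboron glycolate enolate 12 through a chair Zimmerman–Traxler transition state, in which the (S)-benzyl auxiliary shields one enolate face, should set both new stereocentres (2S,3R; later C3 and C2 of ring F) in the syn relation that becomes 2,3-cis.

Step 7
Reactants: 13 (S)-4-benzyl-3-[(2S,3R)-2-(benzyloxy)-3-hydroxy-3-[3,4,5-tris(benzyloxy)phenyl]propanoyl]oxazolidin-2-one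
Product: 14 (1R,2R)-2-(benzyloxy)-1-[3,4,5-tris(benzyloxy)phenyl]propane-1,3-diol
Conditions: LiBH4, MeOH, THF, 0 °C
Reagents that add atoms: none
Why: reductive cleavage of the N-acyl oxazolidinone with LiBH4 gives the primary alcohol and returns the auxiliary; neither stereocentre is epimerised and the benzyl ethers are inert.

Step 8
Reactants: 14 (1R,2R)-2-(benzyloxy)-1-[3,4,5-tris(benzyloxy)phenyl]propane-1,3-diol
Product: 15 (1R,2S)-2-(benzyloxy)-3-iodo-1-[3,4,5-tris(benzyloxy)phenyl]propan-1-ol
Conditions: I2, PPh3, imidazole, CH2Cl2, 0 °C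
Reagents that add atoms: iodine, II
Why: Garegg–Samuelsson (Appel-type) iodination, selective for the unhindered primary hydroxyl over the secondary benzylic one at 0 °C; no stereocentre reacts (the descriptor at C2 changes only through the priority of iodine).

Step 9
Reactants: 7 4β-[2,4-bis(benzyloxy)-6-iodophenyl]-3,5,7,4'-tetra-O-benzyl-(−)-epiafzelechin, 15 (1R,2S)-2-(benzyloxy)-3-iodo-1-[3,4,5-tris(benzyloxy)phenyl]propan-1-ol
Product: 17 3,5,7,4'-tetra-O-benzyl-(−)-epiafzelechin-(4β→8)-3,5,7,3',4',5'-hexa-O-benzyl-(−)-epigallocatechin, via arylpalladium iodide 16 (not isolated)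
Conditions: Pd(OAc)2 (10 mol %), RuPhos (20 mol %), norbornene (2 equiv), Cs2CO3 (3 equiv), 15 (2 equiv), 1,4-dioxane, 100 °C
Reagents that add atoms: none
Why: Proposed new method: zerovalent palladium inserts into the C8a–I bond of 7, norbornene carbopalladation and C–H palladation at C4a (the only free ortho position, since C8 carries the upper flavan) give the aryl–norbornyl palladacycle, whose oxidative addition to the primary C–I bond of 15 (tetravalent palladium) and reductive elimination forge C4–C4a; the now doubly ortho-substituted aryl expels norbornene to give arylpalladium iodide 16, and Cs2CO3-assisted binding of the C2 alkoxide followed by C–O reductive elimination forges O1–C8a. The closest known reaction types are the palladium/norbornene annulation of ortho-substituted aryl iodides with epoxides to 2,3-dihydrobenzofurans and with bromoalkylamines to tetrahydroquinolines, and the palladium-catalysed intramolecular etherification of secondary alcohols to chromans; new here are the γ-iodo secondary benzylic alcohol as partner and the closure of a six-membered oxygen ring within the annulation. Ring F is closed as a formal [4+2] annulation of the O1–C2–C3–C4 chain across C4a–C8a, the last event being C(sp2)–O reductive elimination from a seven-membered oxapalladacycle. No stereocentre is created: C2 and C3 come from the aldol and are not touched, because the reacting carbon is the CH2 group (C4) and the C2–O bond is never broken, so the 2,3-cis relation is conserved. The step needs ortho-site control (C8 is blocked and the iodine position fixes the 4→8 connectivity), closure by the C2 oxygen only (O3 is benzylated and neither 7 nor 15 has another free hydroxyl) and C–O reductive elimination faster than β-hydride elimination of the secondary alkoxide, for which the bulky electron-rich RuPhos and the ortho-disubstituted aryl group are chosen.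

Step 10
Reactants: 17 3,5,7,4'-tetra-O-benzyl-(−)-epiafzelechin-(4β→8)-3,5,7,3',4',5'-hexa-O-benzyl-(−)-epigallocatechin
Product: 18 (−)-epiafzelechin-(4β→8)-(−)-epigallocatechin (CNP0290824.1)
Conditions: H2 (1 atm), Pd(OH)2/C, THF/MeOH/H2O, rt, filtration under argon
Reagents that add atoms: none
Why: hydrogenolysis of all ten benzyl ethers over Pd(OH)2/C; the interflavan C4–C8 bond and the cyclic benzylic C2–O1 bonds should survive these neutral conditions, and no stereocentre is affected.

Compound list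
1 | (−)-epiafzelechin, (2R,3R)-2-(4-hydroxyphenyl)chromane-3,5,7-triol | Oc1ccc([C@H]2Oc3cc(O)cc(O)c3C[C@H]2O)cc1 | starting material
2 | 3,5,7,4'-tetra-O-benzyl-(−)-epiafzelechin (2R,3R, 2,3-cis) | c1ccccc1COc1ccc([C@H]2Oc3cc(OCc4ccccc4)cc(OCc4ccccc4)c3C[C@H]2OCc5ccccc5)cc1 | intermediate
3 | 3,5,7,4'-tetra-O-benzyl-4β-(2-ethoxyethoxy)-(−)-epiafzelechin (2,3-cis, 3,4-trans) | c1ccccc1COc1ccc([C@H]2Oc3cc(OCc4ccccc4)cc(OCc4ccccc4)c3[C@H](OCCOCC)[C@H]2OCc5ccccc5)cc1 | intermediate
4 | 5-iodoresorcinol (5-iodobenzene-1,3-diol) | Oc1cc(O)cc(I)c1 | starting material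
5 | 1,3-bis(benzyloxy)-5-iodobenzene | Ic1cc(OCc2ccccc2)cc(OCc2ccccc2)c1 | intermediate
6 | C4 cation of 3,5,7,4'-tetra-O-benzyl-epiafzelechin, triflate salt (forms in the flask) | c1ccccc1COc1ccc([C@H]2Oc3cc(OCc4ccccc4)cc(OCc4ccccc4)c3[CH+][C@H]2OCc5ccccc5)cc1.[O-]S(=O)(=O)C(F)(F)F | intermediate
7 | 4β-[2,4-bis(benzyloxy)-6-iodophenyl]-3,5,7,4'-tetra-O-benzyl-(−)-epiafzelechin (2,3-cis, 3,4-trans) | c1ccccc1COc1ccc([C@H]2Oc3cc(OCc4ccccc4)cc(OCc4ccccc4)c3[C@H](c3c(OCc4ccccc4)cc(OCc4ccccc4)cc3I)[C@H]2OCc5ccccc5)cc1 | intermediate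
8 | (S)-4-benzyloxazolidin-2-one | O=C1OC[C@H](Cc2ccccc2)N1 | starting material
9 | (benzyloxy)acetyl chloride | ClC(=O)COCc1ccccc1 | starting material
10 | (S)-4-benzyl-3-[(benzyloxy)acetyl]oxazolidin-2-one | O=C(COCc1ccccc1)N2C(=O)OC[C@@H]2Cc3ccccc3 | intermediate
11 | 3,4,5-tris(benzyloxy)benzaldehyde | O=Cc1cc(OCc2ccccc2)c(OCc2ccccc2)c(OCc2ccccc2)c1 | starting material
12 | Z dibutylboron enolate of 10 (O–B cis to the benzyloxy group; forms in the flask) | CCCCB(CCCC)O/C(=C\OCc1ccccc1)N2C(=O)OC[C@@H]2Cc3ccccc3 | intermediate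
13 | (S)-4-benzyl-3-[(2S,3R)-2-(benzyloxy)-3-hydroxy-3-[3,4,5-tris(benzyloxy)phenyl]propanoyl]oxazolidin-2-one (syn aldol) | O=C([C@@H](OCc1ccccc1)[C@H](O)c1cc(OCc2ccccc2)c(OCc2ccccc2)c(OCc2ccccc2)c1)N1C(=O)OC[C@@H]1Cc1ccccc1 | intermediate
14 | (1R,2R)-2-(benzyloxy)-1-[3,4,5-tris(benzyloxy)phenyl]propane-1,3-diol | OC[C@@H](OCc1ccccc1)[C@H](O)c1cc(OCc2ccccc2)c(OCc2ccccc2)c(OCc2ccccc2)c1 | intermediate
15 | (1R,2S)-2-(benzyloxy)-3-iodo-1-[3,4,5-tris(benzyloxy)phenyl]propan-1-ol | IC[C@@H](OCc1ccccc1)[C@H](O)c1cc(OCc2ccccc2)c(OCc2ccccc2)c(OCc2ccccc2)c1 | intermediate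
16 | ortho-alkylated arylpalladium iodide: 7 carrying the C4–C3–C2 chain of 15 on C4a and Pd–I on C8a (divalent palladium, phosphine not drawn; forms in the flask) | c1ccccc1COc1ccc([C@H]2Oc3cc(OCc4ccccc4)cc(OCc4ccccc4)c3[C@H](c3c(OCc4ccccc4)cc(OCc4ccccc4)c(C[C@@H](OCc4ccccc4)[C@H](O)c4cc(OCc6ccccc6)c(OCc6ccccc6)c(OCc6ccccc6)c4)c3[Pd]I)[C@H]2OCc5ccccc5)cc1 | intermediate
17 | 3,5,7,4'-tetra-O-benzyl-(−)-epiafzelechin-(4β→8)-3,5,7,3',4',5'-hexa-O-benzyl-(−)-epigallocatechin | c1ccccc1COc1ccc([C@H]2Oc3cc(OCc4ccccc4)cc(OCc4ccccc4)c3[C@H](c3c(OCc4ccccc4)cc(OCc4ccccc4)c4c3O[C@H](c3cc(OCc6ccccc6)c(OCc6ccccc6)c(OCc6ccccc6)c3)[C@H](OCc3ccccc3)C4)[C@H]2OCc5ccccc5)cc1 | intermediate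
18 | (−)-epiafzelechin-(4β→8)-(−)-epigallocatechin, CNP0290824.1 | Oc1ccc([C@H]2Oc3cc(O)cc(O)c3[C@H](c3c(O)cc(O)c4c3O[C@H](c3cc(O)c(O)c(O)c3)[C@H](O)C4)[C@H]2O)cc1 | target

Total step count: 10. Longest linear sequence: 6 steps (steps 5, 6, 7, 8, 9, 10).

Steps most likely to fail

Step 9 (Proposed new method). The palladium-bound secondary benzylic alkoxide may undergo β-hydride elimination instead of C–O reductive elimination, which would reduce the ipso position. Iodo alcohol 15 may also close to an oxetane under the base before the palladacycle consumes it, and C–H palladation at the hindered C4a may be slow. Fallback with known chemistry, setting out from 3 and coming back at 17: commercial (−)-epigallocatechin is per-benzylated (NaH, BnBr, DMF) to 3,5,7,3',4',5'-hexa-O-benzyl-(−)-epigallocatechin F1. Compound 3 is then coupled with an excess of F1 under TMSOTf in CH2Cl2 at −78 °C, the established Friedel–Crafts union of a flavan C4 cation with C8 of a second flavan (4β by anti attack). This should give 17 directly, and step 10 follows.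

Step 4. Cation 6 may be captured by ring A of a second molecule (self-condensation) faster than by the weakly nucleophilic iodoarene, and attack may occur at the position between the two benzyloxy groups instead of next to iodine. Fallback, setting out from 3 and coming back at 7: the cation from 3 is trapped by the far more nucleophilic 3,5-bis(benzyloxy)phenol (TMSOTf, CH2Cl2, −78 °C), which reacts next to its free hydroxyl, to give 4β-[2,4-bis(benzyloxy)-6-hydroxyphenyl]-3,5,7,4'-tetra-O-benzyl-(−)-epiafzelechin F2. Triflation (Tf2O, pyridine, CH2Cl2) gives the aryl triflate F3. Stille-type stannylation (Pd(PPh3)4, Me3SnSnMe3, LiCl, 1,4-dioxane, 100 °C) gives the aryl trimethylstannane F4, and iododestannylation (I2, CH2Cl2, 0 °C) returns aryl iodide 7.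

Step 8. The phosphonium reagent may also activate the electron-rich secondary benzylic hydroxyl, leading to a benzylic iodide, elimination or oxetane formation, which erodes the primary selectivity. Fallback, setting out from 14 and coming back at 15: selective sulfonylation of the primary hydroxyl (TsCl, pyridine, 0 °C) gives (2R,3R)-2-(benzyloxy)-3-hydroxy-3-[3,4,5-tris(benzyloxy)phenyl]propyl 4-methylbenzenesulfonate F5, and Finkelstein exchange (NaI, acetone, 50 °C) gives 15.

Further compounds
F1 | step 9 | 3,5,7,3',4',5'-hexa-O-benzyl-(−)-epigallocatechin (2R,3R) | c1c(OCc3ccccc3)cc(OCc3ccccc3)c2c1O[C@H](c1cc(OCc3ccccc3)c(OCc3ccccc3)c(OCc3ccccc3)c1)[C@H](OCc1ccccc1)C2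
F2 | step 4 | 4β-[2,4-bis(benzyloxy)-6-hydroxyphenyl]-3,5,7,4'-tetra-O-benzyl-(−)-epiafzelechin | c1ccccc1COc1ccc([C@H]2Oc3cc(OCc4ccccc4)cc(OCc4ccccc4)c3[C@H](c3c(OCc4ccccc4)cc(OCc4ccccc4)cc3O)[C@H]2OCc5ccccc5)cc1
F3 | step 4 | aryl triflate of F2 | c1ccccc1COc1ccc([C@H]2Oc3cc(OCc4ccccc4)cc(OCc4ccccc4)c3[C@H](c3c(OCc4ccccc4)cc(OCc4ccccc4)cc3OS(=O)(=O)C(F)(F)F)[C@H]2OCc5ccccc5)cc1
F4 | step 4 | 4β-[2,4-bis(benzyloxy)-6-(trimethylstannyl)phenyl]-3,5,7,4'-tetra-O-benzyl-(−)-epiafzelechin | c1ccccc1COc1ccc([C@H]2Oc3cc(OCc4ccccc4)cc(OCc4ccccc4)c3[C@H](c3c(OCc4ccccc4)cc(OCc4ccccc4)cc3[Sn](C)(C)C)[C@H]2OCc5ccccc5)cc1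
F5 | step 8 | (2R,3R)-2-(benzyloxy)-3-hydroxy-3-[3,4,5-tris(benzyloxy)phenyl]propyl 4-methylbenzenesulfonate | Cc1ccc(cc1)S(=O)(=O)OC[C@@H](OCc1ccccc1)[C@H](O)c1cc(OCc2ccccc2)c(OCc2ccccc2)c(OCc2ccccc2)c1
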